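Everything rests on cutting the O1–C6 bond of ring B. Ring B carries oxygen on C3 next to the quaternary ether carbon C2 and bromine on C5, which is the substitution pattern of a 2H-pyran-3(6H)-one and therefore of an oxidised 2-furyl carbinol. In a single operation the Achmatowicz oxidation of a furan closes ring B, creates the C3 carbonyl, leaves the C4=C5 enone that later takes bromide at C5, and makes C6 a ketal carbon ready for its second methyl. Its precursor is the (R)-configured tertiary 5-methyl-2-furyl methyl carbinol that already carries the complete bromochloro ring A, made from an Evans Diels–Alder adduct of isoprene.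

Key step: step 8

Assumption: ring B is numbered O1, C2 (carries ring A), C3 (oxygen), C4, C5 (Br), C6 (CMe2) and ring A as a 3-bromo-4-chloro-4-methylcyclohexyl group; the enantiomer of the bis(sulfonamide) diol ligand in step 7 is the one that transfers the alkyl group to the Si face of aryl alkyl ketones, its antipode being equally available.

Step 1
Reactants: 1 (R)-4-benzyl-1,3-oxazolidin-2-one; 2 acryloyl chloride
Product: 4 (R)-3-acryloyl-4-benzyl-1,3-oxazolidin-2-one, via lithium oxazolidinide 3 (not isolated)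
Conditions: n-BuLi, THF, −78 °C; then 2, −78 °C
Reagents that add atoms: none
Why: N-Acylation of the lithiated oxazolidinone by the acid chloride (nucleophilic acyl substitution) at −78 °C is the standard imide synthesis and the low temperature suppresses polymerisation of the acrylimide.

Step 2
Reactants: 4 (R)-3-acryloyl-4-benzyl-1,3-oxazolidin-2-one; 5 isoprene
Product: 6 (R)-4-benzyl-3-[(S)-4-methylcyclohex-3-ene-1-carbonyl]-1,3-oxazolidin-2-one
Conditions: Et2AlCl (1.4 equiv), CH2Cl2, −78 °C; recrystallise
Reagents that add atoms: none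
Why: Evans asymmetric Diels–Alder reaction: Et2AlCl chelates both imide carbonyls, isoprene adds with para regiochemistry to the face of the s-cis acrylimide away from the benzyl group, and this sets C1 of ring A as S.

Step 3
Reactants: 6 (R)-4-benzyl-3-[(S)-4-methylcyclohex-3-ene-1-carbonyl]-1,3-oxazolidin-2-one
Product: 7 (R)-4-benzyl-3-[(1S,3R,4R)-3-chloro-4-hydroxy-4-methylcyclohexane-1-carbonyl]-1,3-oxazolidin-2-one
Conditions: trichloroisocyanuric acid (0.35 equiv), acetone–H2O (5:1), 0 °C to rt
Reagents that add atoms: trichloroisocyanuric acid, O=C1N(Cl)C(=O)N(Cl)C(=O)N1Cl; water, O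
Why: Chlorohydrin formation (cohalogenation of an alkene with electrophilic chlorine in water) is expected to follow the trans-diaxial (Fürst–Plattner) course known for bromohydrins of 4-substituted 1-methylcyclohexenes, the chloronium ion on the face anti to the acyl group being opened by water at the tertiary carbon, which sets C3 (Cl, trans to the acyl group) as R and C4 (OH, cis to it) as R.

Step 4
Reactants: 7 (R)-4-benzyl-3-[(1S,3R,4R)-3-chloro-4-hydroxy-4-methylcyclohexane-1-carbonyl]-1,3-oxazolidin-2-one
Product: 9 (R)-4-benzyl-3-[(1S,3S,4S)-3-bromo-4-chloro-4-methylcyclohexane-1-carbonyl]-1,3-oxazolidin-2-one, via diaxial bromochloride 8 (not isolated)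
Conditions: anhydrous HBr, CH2Cl2, 0 °C; concentrate; MeNO2, 80 °C; unchanged 8 is separated and heated again
Reagents that add atoms: hydrogen bromide, Br
Why: Substitution of the tertiary alcohol by HBr should proceed with retention through the anti-periplanar chlorine (bridged chloronium ion opened at the tertiary carbon in the trans-diaxial sense) to give 8, and on heating in a polar solvent this trans-diaxial tertiary bromide/secondary chloride undergoes the known diaxial-to-diequatorial 1,2-interchange of vicinal dihalides, each halogen migrating on its own ring face, so that Br arrives equatorial on C3 cis to the acyl group (3S) and Cl equatorial on C4 trans to it (4S).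

Step 5
Reactants: 9 (R)-4-benzyl-3-[(1S,3S,4S)-3-bromo-4-chloro-4-methylcyclohexane-1-carbonyl]-1,3-oxazolidin-2-one
Product: 11 (1S,3S,4S)-3-bromo-4-chloro-4-methylcyclohexane-1-carboxylic acid, via peroxy acid 10 (not isolated)
Conditions: LiOH, H2O2, THF–H2O (3:1), 0 °C; then Na2SO3; HCl to pH 2
Reagents that add atoms: hydrogen peroxide, OO
Why: Hydroperoxide-mediated hydrolysis of an N-acyloxazolidinone attacks the exocyclic carbonyl selectively even in α-branched imides, the peroxy acid is reduced by sulfite, no stereocentre is touched and the auxiliary is recovered.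

Step 6
Reactants: 11 (1S,3S,4S)-3-bromo-4-chloro-4-methylcyclohexane-1-carboxylic acid; 12 2-methylfuran
Product: 14 [(1S,3S,4S)-3-bromo-4-chloro-4-methylcyclohexyl](5-methylfuran-2-yl)methanone, via mixed anhydride 13 (not isolated)
Conditions: (CF3CO)2O, CH2Cl2, 0 °C; then 12 (3 equiv), 0 °C to rt
Reagents that add atoms: none
Why: Friedel–Crafts acylation of the electron-rich furan by the acyl trifluoroacetate formed in situ takes place at the free α-position (C5 of 2-methylfuran) without a metal Lewis acid or base, so neither C1 of ring A epimerises nor the halides are eliminated.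

Step 7
Reactants: 14 [(1S,3S,4S)-3-bromo-4-chloro-4-methylcyclohexyl](5-methylfuran-2-yl)methanone
Product: 15 (1R)-1-[(1S,3S,4S)-3-bromo-4-chloro-4-methylcyclohexyl]-1-(5-methylfuran-2-yl)ethan-1-ol
Conditions: Me2Zn (3 equiv), Ti(OiPr)4 (1.2 equiv), trans-1,2-bis(2-hydroxycamphor-10-sulfonamido)cyclohexane (10 mol %), toluene–hexane, rt; aqueous NH4Cl
Reagents that add atoms: dimethylzinc, C[Zn]C
Why: Catalytic enantioselective addition of a dialkylzinc to an aryl alkyl ketone (Ti(OiPr)4 with a bis(sulfonamide) diol ligand) is used because C1 of ring A, flanked by two nearly identical methylene arms, exerts no useful 1,2-induction, so the catalyst alone directs methyl to the Si face and sets the carbinol carbon (the future C2) as R.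

Step 8
Reactants: 15 (1R)-1-[(1S,3S,4S)-3-bromo-4-chloro-4-methylcyclohexyl]-1-(5-methylfuran-2-yl)ethan-1-ol
Product: 17 (2R)-2-[(1S,3S,4S)-3-bromo-4-chloro-4-methylcyclohexyl]-6-hydroxy-2,6-dimethyl-2H-pyran-3(6H)-one (both C6 anomers), via Z-enedione 16 (not isolated)
Conditions: NBS (1.05 equiv), NaHCO3, NaOAc, THF–H2O (4:1), 0 °C
Reagents that add atoms: water, O
Why: Achmatowicz oxidative rearrangement: NBS brominates the furan at its methyl-bearing α-carbon, water adds and bromide is lost, and the 2,5-dioxygenated dihydrofuran opens to the (Z)-2-ene-1,4-dione 16. The tertiary C2 hydroxyl then adds to the C6 methyl ketone in a 6-exo-trig hemiketalisation that forms the O1–C6 bond and closes ring B as the 6-hydroxy-2H-pyran-3(6H)-one. The closest precedents are NBS-mediated Achmatowicz reactions of tertiary 2-furyl carbinols and of 5-alkylfurans. No stereocentre of consequence is created: C2 is carried through unchanged from step 7, and the C6 anomers equilibrate and later converge on the gem-dimethyl carbon. The selectivity needed is oxidation of the furan alone, which is secured because ring A holds only saturated C–Cl and C–Br bonds that are inert to NBS, and because the NaHCO3/NaOAc buffer prevents acid ionisation of the furyl carbinol and Z-to-E isomerisation of the enedione.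

Step 9
Reactants: 17 (2R)-2-[(1S,3S,4S)-3-bromo-4-chloro-4-methylcyclohexyl]-6-hydroxy-2,6-dimethyl-2H-pyran-3(6H)-one
Product: 18 (2R)-2-[(1S,3S,4S)-3-bromo-4-chloro-4-methylcyclohexyl]-2,6-dimethyl-3-oxo-3,6-dihydro-2H-pyran-6-yl acetate (both C6 anomers)
Conditions: Ac2O, Et3N, DMAP (cat.), CH2Cl2, 0 °C to rt
Reagents that add atoms: acetic anhydride, CC(=O)OC(C)=O
Why: DMAP-catalysed O-acylation of the anomeric hydroxyl turns the hemiketal into an ionisable ketal acetate; both C6 anomers are usable because C6 loses its stereogenicity in step 10, and no oxidopyrylium can form since C2 bears no hydrogen.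

Step 10
Reactants: 18 (2R)-2-[(1S,3S,4S)-3-bromo-4-chloro-4-methylcyclohexyl]-2,6-dimethyl-3-oxo-3,6-dihydro-2H-pyran-6-yl acetate
Product: 19 (2R)-2-[(1S,3S,4S)-3-bromo-4-chloro-4-methylcyclohexyl]-2,6,6-trimethyl-2H-pyran-3(6H)-one
Conditions: AlMe3 (2.5 equiv), CH2Cl2, −78 to −30 °C; aqueous work-up
Reagents that add atoms: trimethylaluminium, C[Al](C)C
Why: Lewis acid-mediated anomeric C-methylation (organoaluminium substitution of a ketal acetate): AlMe3 ionises the C6 acetate to the ring oxocarbenium ion and the [Me3Al(OAc)]− counter-ion returns a methyl group to C6, which thereby becomes the non-stereogenic gem-dimethyl carbon, while the hindered conjugated C3 ketone and the tertiary chloride, deactivated by its vicinal bromine, should react more slowly at low temperature.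

Step 11
Reactants: 19 (2R)-2-[(1S,3S,4S)-3-bromo-4-chloro-4-methylcyclohexyl]-2,6,6-trimethyl-2H-pyran-3(6H)-one
Product: 21 caespitol (2R,3R,5R)-5-bromo-2-[(1S,3S,4S)-3-bromo-4-chloro-4-methylcyclohexyl]-2,6,6-trimethyloxan-3-ol, via bromoketone 20 (not isolated)
Conditions: anhydrous HBr, CH2Cl2, −40 °C; evaporate cold; LiBH(sec-Bu)3, THF, −78 °C; H2O
Reagents that add atoms: hydrogen bromide, Br
Why: Hydrobromination of the enone by conjugate addition should place bromide on C5 trans to ring A (5R) through axial attack anti to the pseudoaxial C6 methyl in the enone conformer that turns the bulky ring A perpendicular to the carbonyl, and the bulky hydride then attacks C3 from the face of the C2 methyl, away from ring A (equatorial attack on the chair), to give the axial 3R alcohol trans to bromine, as in LiBH(sec-Bu)3 reductions of tetrahydropyran-3-ones and of ketones flanked by an axial methyl group.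

Step 12
Reactants: 21 caespitol (2R,3R,5R)-5-bromo-2-[(1S,3S,4S)-3-bromo-4-chloro-4-methylcyclohexyl]-2,6,6-trimethyloxan-3-ol
Product: 22 8-acetylcaespitol (2R,3R,5R)-5-bromo-2-[(1S,3S,4S)-3-bromo-4-chloro-4-methylcyclohexyl]-2,6,6-trimethyloxan-3-yl acetate
Conditions: Ac2O, pyridine, DMAP (cat.), CH2Cl2, rt
Reagents that add atoms: acetic anhydride, CC(=O)OC(C)=O
Why: DMAP-catalysed acetylation (nucleophilic acyl transfer) of the hindered axial C3 hydroxyl with retention of all stereocentres gives the target.

Compound list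
1 | (R)-4-benzyl-1,3-oxazolidin-2-one | O=C1N[C@H](Cc2ccccc2)CO1 | starting material
2 | acryloyl chloride | C=CC(=O)Cl | starting material
3 | lithium (R)-4-benzyl-2-oxo-1,3-oxazolidin-3-ide | [Li+].O=C1[N-][C@H](Cc2ccccc2)CO1 | intermediate (not isolated)
4 | (R)-3-acryloyl-4-benzyl-1,3-oxazolidin-2-one | C=CC(=O)N1[C@H](Cc2ccccc2)COC1=O | intermediate
5 | isoprene | CC(=C)C=C | starting material
6 | (R)-4-benzyl-3-[(S)-4-methylcyclohex-3-ene-1-carbonyl]-1,3-oxazolidin-2-one | CC1=CC[C@H](CC1)C(=O)N1[C@H](Cc2ccccc2)COC1=O | intermediate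
7 | (R)-4-benzyl-3-[(1S,3R,4R)-3-chloro-4-hydroxy-4-methylcyclohexane-1-carbonyl]-1,3-oxazolidin-2-one (Cl and OH trans-diaxial) | O=C([C@H]1CC[C@](O)(C)[C@H](Cl)C1)N1[C@H](Cc2ccccc2)COC1=O | intermediate
8 | (R)-4-benzyl-3-[(1S,3R,4R)-4-bromo-3-chloro-4-methylcyclohexane-1-carbonyl]-1,3-oxazolidin-2-one (tertiary Br and secondary Cl trans-diaxial) | O=C([C@H]1CC[C@](Br)(C)[C@H](Cl)C1)N1[C@H](Cc2ccccc2)COC1=O | intermediate (not isolated)
9 | (R)-4-benzyl-3-[(1S,3S,4S)-3-bromo-4-chloro-4-methylcyclohexane-1-carbonyl]-1,3-oxazolidin-2-one (Br and Cl trans-diequatorial) | O=C([C@H]1CC[C@](C)(Cl)[C@@H](Br)C1)N1[C@H](Cc2ccccc2)COC1=O | intermediate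
10 | (1S,3S,4S)-3-bromo-4-chloro-4-methylcyclohexane-1-carboperoxoic acid (present as its lithium salt) | OOC(=O)[C@H]1CC[C@](C)(Cl)[C@@H](Br)C1 | intermediate (not isolated)
11 | (1S,3S,4S)-3-bromo-4-chloro-4-methylcyclohexane-1-carboxylic acid | OC(=O)[C@H]1CC[C@](C)(Cl)[C@@H](Br)C1 | intermediate
12 | 2-methylfuran | Cc1ccco1 | starting material
13 | (1S,3S,4S)-3-bromo-4-chloro-4-methylcyclohexane-1-carboxylic trifluoroacetic anhydride | FC(F)(F)C(=O)OC(=O)[C@H]1CC[C@](C)(Cl)[C@@H](Br)C1 | intermediate (not isolated)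
14 | [(1S,3S,4S)-3-bromo-4-chloro-4-methylcyclohexyl](5-methylfuran-2-yl)methanone | Cc1ccc(o1)C(=O)[C@H]1CC[C@](C)(Cl)[C@@H](Br)C1 | intermediate
15 | (1R)-1-[(1S,3S,4S)-3-bromo-4-chloro-4-methylcyclohexyl]-1-(5-methylfuran-2-yl)ethan-1-ol | Cc1ccc(o1)[C@](C)(O)[C@H]2CC[C@](C)(Cl)[C@@H](Br)C2 | intermediate (key-step precursor)
16 | (3Z,6R)-6-[(1S,3S,4S)-3-bromo-4-chloro-4-methylcyclohexyl]-6-hydroxyhept-3-ene-2,5-dione | CC(=O)/C=C\C(=O)[C@](C)(O)[C@H]1CC[C@](C)(Cl)[C@@H](Br)C1 | intermediate (not isolated)
17 | (2R)-2-[(1S,3S,4S)-3-bromo-4-chloro-4-methylcyclohexyl]-6-hydroxy-2,6-dimethyl-2H-pyran-3(6H)-one (C6 anomers) | CC1(O)C=CC(=O)[C@](C)(O1)[C@H]2CC[C@](C)(Cl)[C@@H](Br)C2 | intermediate (key-step product)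
18 | (2R)-2-[(1S,3S,4S)-3-bromo-4-chloro-4-methylcyclohexyl]-2,6-dimethyl-3-oxo-3,6-dihydro-2H-pyran-6-yl acetate (C6 anomers) | CC(=O)OC1(C)C=CC(=O)[C@](C)(O1)[C@H]2CC[C@](C)(Cl)[C@@H](Br)C2 | intermediate
19 | (2R)-2-[(1S,3S,4S)-3-bromo-4-chloro-4-methylcyclohexyl]-2,6,6-trimethyl-2H-pyran-3(6H)-one | CC1(C)C=CC(=O)[C@](C)(O1)[C@H]2CC[C@](C)(Cl)[C@@H](Br)C2 | intermediate
20 | (2R,5R)-5-bromo-2-[(1S,3S,4S)-3-bromo-4-chloro-4-methylcyclohexyl]-2,6,6-trimethyloxan-3-one | O=C1C[C@@H](Br)C(C)(C)O[C@]1(C)[C@H]1CC[C@](C)(Cl)[C@@H](Br)C1 | intermediate (not isolated)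
21 | caespitol, (2R,3R,5R)-5-bromo-2-[(1S,3S,4S)-3-bromo-4-chloro-4-methylcyclohexyl]-2,6,6-trimethyloxan-3-ol | O[C@@H]1C[C@@H](Br)C(C)(C)O[C@]1(C)[C@H]1CC[C@](C)(Cl)[C@@H](Br)C1 | intermediate
22 | 8-acetylcaespitol, (2R,3R,5R)-5-bromo-2-[(1S,3S,4S)-3-bromo-4-chloro-4-methylcyclohexyl]-2,6,6-trimethyloxan-3-yl acetate | CC(=O)O[C@@H]1C[C@@H](Br)C(C)(C)O[C@]1(C)[C@H]1CC[C@](C)(Cl)[C@@H](Br)C1 | target

Total step count: 12. Longest linear sequence: 12 steps (1 to 22).

Steps most likely to fail

Step 11. The facial selectivity of bromide addition to C5 may be weak or reversed, because the two C2 substituents bias the enone conformers only slightly, and the β-bromoketone may lose HBr again before the hydride arrives. The fallback sets out from enone 19, places oxygen on C5 first and lets bromide enter with inversion. Weitz–Scheffer epoxidation (t-BuOOH, DBU, CH2Cl2) would give the 4,5-epoxy ketone F1 on the face that nucleophiles prefer, with epimers separable at this stable stage. SmI2 in THF–MeOH at −78 °C would cleave the C4–O bond to the β-hydroxy ketone F2. Narasaka–Prasad reduction (Et2BOMe, NaBH4, THF–MeOH, −78 °C) would tie C3 to C5 as the syn-3,5-diol F3. Trimethyl orthoacetate with PPTS would give the cyclic orthoacetate F4. Acetyl bromide would open F4 through the 1,3-dioxan-2-ylium ion, bromide attacking the less hindered C5 with inversion while the acetyl group stays on O3. This comes back to the route at the target 22.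

Step 10. Methyl may add to the C3 carbonyl in competition with substitution at C6, and the Lewis acid may ionise other sites. The fallback sets out from ketal acetate 18 and removes the carbonyl for the duration of the substitution. Luche reduction (NaBH4, CeCl3·7H2O, MeOH, −78 °C) would give the allylic alcohol acetate F5, whose C3 configuration is immaterial. AlMe3 in CH2Cl2 would then methylate the anomeric carbon of this allylic ketal acetate to the gem-dimethyl allylic alcohol F6. Oxidation with MnO2 in CH2Cl2 would restore the enone and return to the route at 19.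

Step 7. Methyl transfer to the hindered, electron-rich furyl ketone may be slow or poorly face-selective under catalyst control. The fallback sets out from ketone 14 and replaces catalyst control by separation. MeMgBr pre-complexed with CeCl3 in THF at −78 °C would add without enolisation and without facial bias, giving 15 together with its carbinol epimer F7. The two would be separated by chromatography, and the route is rejoined at 15.

Further compounds
F1 | step 11 | (2R)-2-[(1S,3S,4S)-3-bromo-4-chloro-4-methylcyclohexyl]-4,5-epoxy-2,6,6-trimethyloxan-3-one, oxirane oxygen on the ring-A face | O=C1[C@@H]2O[C@@H]2C(C)(C)O[C@]1(C)[C@H]1CC[C@](C)(Cl)[C@@H](Br)C1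
F2 | step 11 | (2R,5S)-2-[(1S,3S,4S)-3-bromo-4-chloro-4-methylcyclohexyl]-5-hydroxy-2,6,6-trimethyloxan-3-one | O=C1C[C@H](O)C(C)(C)O[C@]1(C)[C@H]1CC[C@](C)(Cl)[C@@H](Br)C1
F3 | step 11 | (2R,3R,5S)-2-[(1S,3S,4S)-3-bromo-4-chloro-4-methylcyclohexyl]-2,6,6-trimethyloxane-3,5-diol | O[C@@H]1C[C@H](O)C(C)(C)O[C@]1(C)[C@H]1CC[C@](C)(Cl)[C@@H](Br)C1
F4 | step 11 | cyclic methyl orthoacetate of F3 (2-methoxy-2-methyl-1,3-dioxane bridging O3 and O5) | COC3(C)O[C@@H]1C[C@H](O3)C(C)(C)O[C@]1(C)[C@H]1CC[C@](C)(Cl)[C@@H](Br)C1
F5 | step 10 | (2R)-2-[(1S,3S,4S)-3-bromo-4-chloro-4-methylcyclohexyl]-3-hydroxy-2,6-dimethyl-3,6-dihydro-2H-pyran-6-yl acetate (C3 and C6 epimers) | CC(=O)OC1(C)C=CC(O)[C@](C)(O1)[C@H]2CC[C@](C)(Cl)[C@@H](Br)C2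
F6 | step 10 | (2R)-2-[(1S,3S,4S)-3-bromo-4-chloro-4-methylcyclohexyl]-2,6,6-trimethyl-3,6-dihydro-2H-pyran-3-ol (C3 epimers) | CC1(C)C=CC(O)[C@](C)(O1)[C@H]2CC[C@](C)(Cl)[C@@H](Br)C2
F7 | step 7 | (1S)-1-[(1S,3S,4S)-3-bromo-4-chloro-4-methylcyclohexyl]-1-(5-methylfuran-2-yl)ethan-1-ol | Cc1ccc(o1)[C@@](C)(O)[C@H]2CC[C@](C)(Cl)[C@@H](Br)C2
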